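The quinone ring of the target is twofold-symmetric apart from the acetyl group: atoms C3–C4–C5 and C6–C1–C2 (C3 and C6 aryl-bearing, C1 and C4 carbonyl, C2 acetoxy, C5 hydroxy) are two copies of one arylpyruvate three-carbon unit laid head to tail. The ring is therefore cut at C2–C3 and C5–C6. A base-mediated twofold Claisen condensation of the S-phenyl thioester of 4-(benzyloxy)phenylpyruvic acid, ArCH2–CO–CO–SPh, should forge both bonds and the six-membered ring, already at the quinone oxidation level, in one operation. Monoacetylation of the resulting dihydroxyquinone and hydrogenolysis of the benzyl ethers complete the route.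

Key step: step 4

Remark: the target has no stereocentre. The ring numbering above is used throughout, and arylpyruvic acid derivatives are drawn as keto forms although they exist largely as enols. The S-phenyl thioester (weakly basic leaving group) and the benzyl ethers (no acidic phenol, neutral removal) are chosen so that the precursor meets the base of step 4 with one acidic site per molecule.

Step 1
Reactants: 1 4-(benzyloxy)benzaldehyde; 2 N-acetylglycine
Product: 4 (Z)-4-[4-(benzyloxy)benzylidene]-2-methyl-1,3-oxazol-5(4H)-one, via 2-methyloxazolone 3 (not isolated)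
Conditions: Ac2O, NaOAc, 100 °C
Reagents that add atoms: none
Why: Erlenmeyer–Plöchl azlactone synthesis, in which Ac2O cyclodehydrates 2 to oxazolone 3, whose acidic C4 methylene condenses with the non-enolisable aldehyde 1 and dehydrates to the thermodynamically preferred Z-alkene, while the benzyl ether is inert.

Step 2
Reactants: 4 (Z)-4-[4-(benzyloxy)benzylidene]-2-methyl-1,3-oxazol-5(4H)-one
Product: 6 3-[4-(benzyloxy)phenyl]-2-oxopropanoic acid, via Z-acetamidoacrylic acid 5 (not isolated)
Conditions: 2 M HCl, 1,4-dioxane, 90 °C, N2
Reagents that add atoms: water, O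
Why: Acid-catalysed azlactone ring opening followed by enamide hydrolysis is the classical conversion of Erlenmeyer azlactones into arylpyruvic acids; dilute aqueous HCl should leave the benzyl aryl ether intact, and the acidic medium suppresses aldol self-condensation of the product.

Step 3
Reactants: 6 3-[4-(benzyloxy)phenyl]-2-oxopropanoic acid; 7 thiophenol
Product: 8 S-phenyl 3-[4-(benzyloxy)phenyl]-2-oxopropanethioate
Conditions: DCC, DMAP (cat.), CH2Cl2, −10 to 0 °C; cold dilute HCl wash; used at once
Reagents that add atoms: none
Why: Steglich-type carbodiimide thioesterification, in which the O-acylisourea of 6 should be intercepted by the soft, strongly nucleophilic thiol faster than by the hydrogen-bonded enol OH, while low temperature, catalytic DMAP and an acid wash guard against premature base-induced self-condensation of 8.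

Step 4
Reactants: 8 S-phenyl 3-[4-(benzyloxy)phenyl]-2-oxopropanethioate (two molecules)
Product: 10 2,5-bis[4-(benzyloxy)phenyl]-3,6-dihydroxy-1,4-benzoquinone, via acyclic trioxo thioester 9 (not isolated)
Conditions: MgBr2·OEt2 (1.2 equiv), i-Pr2NEt (2.5 equiv), CH2Cl2, 0 °C to rt; then 1 M HCl
Reagents that add atoms: none
Why: Proposed new method: Mg2+ chelates the 1,2-dicarbonyl unit of 8, so the amine should convert every molecule into its magnesium enolate ArCH=C(OMg)–COSPh; the benzylic carbon of one enolate then adds to the Mg-activated thioester carbonyl of a second with loss of thiophenolate (intermolecular Claisen, C5–C6, giving 9), and the remaining benzylic enolate carbon attacks the remaining thioester carbonyl (C2–C3). The closest known reaction types are the soft-enolisation C-acylation of thioesters with MgBr2·OEt2 and amine bases and the Claisen–Dieckmann condensation of 2-oxo esters, with the enzymatic dimerisation of arylpyruvate thioesters as the biosynthetic model. The ring closure is a 6-(enolendo)-exo-trig Dieckmann cyclisation, favoured by Baldwin's rules, whereas the competing intramolecular aldol of 9 onto its C2 ketone would be a disfavoured 5-(enolendo)-exo-trig process. The ring is born as a cyclohexane-1,2,4,5-tetraone, which tautomerises to the dihydroxyquinone with no change in oxidation level, and no stereocentre is created. The selectivity required is C-acylation at the thioester carbonyl in preference to aldol addition at the ketone and to O-acylation: complete enolisation removes the ketone as an electrophile, aldolates and enol esters stay reversible (retro-aldol, thiolate-mediated acyl transfer), and only the Claisen pathway drains irreversibly into the magnesium-bound quinone dianion, a doubly vinylogous carboxylate. Because both partners are the same molecule there is no cross-selectivity issue, and only head-to-tail union can close a six-membered carbocycle.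

Step 5
Reactants: 10 2,5-bis[4-(benzyloxy)phenyl]-3,6-dihydroxy-1,4-benzoquinone
Product: 11 2,5-bis[4-(benzyloxy)phenyl]-4-hydroxy-3,6-dioxocyclohexa-1,4-dien-1-yl acetate (2-acetoxy-5-hydroxy-3,6-diaryl-1,4-benzoquinone)
Conditions: Et3N (2.1 equiv), Ac2O (1.0 equiv, slow addition), CH2Cl2/DMF, −40 °C; then cold 0.5 M HCl
Reagents that add atoms: acetic anhydride, CC(=O)OC(C)=O
Why: O-acylation of a vinylogous carboxylate (Schotten–Baumann type), in which the dianion of 10 is the conjugate base of a markedly weaker acid than the monoanion of 11 and carries twice the charge, so the first acetylation should outpace the second, and the symmetry of 10 makes the two oxygens equivalent.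

Step 6
Reactants: 11 2,5-bis[4-(benzyloxy)phenyl]-4-hydroxy-3,6-dioxocyclohexa-1,4-dien-1-yl acetate
Product: 13 4-hydroxy-2,5-bis(4-hydroxyphenyl)-3,6-dioxocyclohexa-1,4-dien-1-yl acetate (the target), via hydroquinone monoacetate 12 (not isolated)
Conditions: H2 (1 atm), Pd/C, THF–EtOAc, rt; filter; then air, rt
Reagents that add atoms: none
Why: Catalytic hydrogenolysis should cleave both benzyl aryl ethers under neutral, non-nucleophilic conditions that spare the enol acetate; the quinone is reduced in passing to hydroquinone 12, in which acetyl migration among the four symmetry-equivalent ring oxygens is degenerate, and aerial oxidation can return only one p-quinone, the target.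

Compound list
1 | 4-(benzyloxy)benzaldehyde | O=Cc1ccc(OCc2ccccc2)cc1 | starting material
2 | N-acetylglycine | CC(=O)NCC(=O)O | starting material
3 | 2-methyl-1,3-oxazol-5(4H)-one | CC1=NCC(=O)O1 | intermediate
4 | (Z)-4-[4-(benzyloxy)benzylidene]-2-methyl-1,3-oxazol-5(4H)-one | CC1=N/C(=C\c2ccc(OCc3ccccc3)cc2)C(=O)O1 | intermediate
5 | (Z)-2-acetamido-3-[4-(benzyloxy)phenyl]prop-2-enoic acid | CC(=O)N/C(=C\c1ccc(OCc2ccccc2)cc1)C(=O)O | intermediate
6 | 3-[4-(benzyloxy)phenyl]-2-oxopropanoic acid | O=C(O)C(=O)Cc1ccc(OCc2ccccc2)cc1 | intermediate
7 | thiophenol (benzenethiol) | Sc1ccccc1 | starting material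
8 | S-phenyl 3-[4-(benzyloxy)phenyl]-2-oxopropanethioate | O=C(Cc1ccc(OCc2ccccc2)cc1)C(=O)Sc1ccccc1 | intermediate
9 | S-phenyl 3,6-bis[4-(benzyloxy)phenyl]-2,4,5-trioxohexanethioate (racemic, readily enolised) | O=C(Sc1ccccc1)C(=O)C(c1ccc(OCc2ccccc2)cc1)C(=O)C(=O)Cc1ccc(OCc2ccccc2)cc1 | intermediate
10 | 2,5-bis[4-(benzyloxy)phenyl]-3,6-dihydroxy-1,4-benzoquinone | O=C1C(O)=C(c2ccc(OCc3ccccc3)cc2)C(=O)C(O)=C1c1ccc(OCc2ccccc2)cc1 | intermediate
11 | 2,5-bis[4-(benzyloxy)phenyl]-4-hydroxy-3,6-dioxocyclohexa-1,4-dien-1-yl acetate | CC(=O)OC1=C(c2ccc(OCc3ccccc3)cc2)C(=O)C(O)=C(c2ccc(OCc3ccccc3)cc2)C1=O | intermediate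
12 | 2,4,5-trihydroxy-3,6-bis(4-hydroxyphenyl)phenyl acetate | CC(=O)Oc1c(-c2ccc(O)cc2)c(O)c(O)c(-c2ccc(O)cc2)c1O | intermediate
13 | 4-hydroxy-2,5-bis(4-hydroxyphenyl)-3,6-dioxocyclohexa-1,4-dien-1-yl acetate (2-acetoxy-5-hydroxy-3,6-bis(4-hydroxyphenyl)-1,4-benzoquinone) | CC(=O)OC1=C(c2ccc(O)cc2)C(=O)C(O)=C(c2ccc(O)cc2)C1=O | target

Total step count: 6. Longest linear sequence: 6 steps (1 → 4 → 6 → 8 → 10 → 11 → 13).

Steps most likely to fail

1. Step 4 (proposed method). What may go wrong:
- aldol-type self-addition or O-acylation may outrun C-acylation;
- chain growth after the first Claisen event may compete with ring closure;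
- the activated thioester may hydrolyse before it condenses.

Fallback by known chemistry: this fallback does not branch from an intermediate of the route. It sets out from commercial materials in place of compound 8 (none of compounds 1–9 is used) and comes back to the route at compound 10. Commercial bromanil (2,3,5,6-tetrabromo-1,4-benzoquinone) is treated with NaOMe in MeOH. Twofold addition–elimination should give 2,5-dibromo-3,6-dimethoxy-1,4-benzoquinone F1. A double Suzuki–Miyaura coupling of F1 with commercial 4-(benzyloxy)phenylboronic acid follows (Pd(PPh3)4, a zerovalent palladium complex, K2CO3, 1,4-dioxane/H2O, 85 °C). It should give 2,5-bis[4-(benzyloxy)phenyl]-3,6-dimethoxy-1,4-benzoquinone F2. Hydrolysis of the two vinylogous methyl esters (NaOH, aqueous 1,4-dioxane, reflux, then HCl) should deliver 10. The benzyl ethers are stable throughout.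

2. Step 5. What may go wrong:
- mono-selectivity may be lost, with over-acylation alongside unreacted diol;
- acetyl groups may scramble between molecules;
- the vinylogous anhydride may hydrolyse during work-up.

Fallback: it sets out from compound 10 and comes back at compound 11. Exhaustive acetylation (Ac2O, pyridine, rt) should give 2,5-bis[4-(benzyloxy)phenyl]-3,6-dioxocyclohexa-1,4-diene-1,4-diyl diacetate F3. One acetate is then removed with LiOH (2.0 equiv) in THF/H2O at 0 °C. One equivalent of hydroxide is consumed by the acetyl group and one by the acidic hydroxyquinone that is liberated, so no nucleophile is left. The anion of 11 is also a far poorer acyl donor than neutral F3. Cold acidification should give 11.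

3. Step 3. What may go wrong:
- acyl transfer to the enol hydroxyl of the arylpyruvic acid, giving oligomeric enol esters;
- rearrangement of the O-acylisourea to the N-acylurea;
- base-induced condensation of the product during the coupling.

Fallback: it sets out from compound 6 and comes back at compound 8. NaBH4 reduction of the keto acid (aqueous NaHCO3/MeOH, 0 °C) should give racemic 3-[4-(benzyloxy)phenyl]-2-hydroxypropanoic acid F4. This acid has no enol and no activated ketone, so carbodiimide coupling with thiophenol 7 (DCC, DMAP cat., CH2Cl2, 0 °C) is ordinary. It should give racemic S-phenyl 3-[4-(benzyloxy)phenyl]-2-hydroxypropanethioate F5. Dess–Martin periodinane oxidation (CH2Cl2, 0 °C) then unveils the ketone under neutral conditions as the last operation, giving 8.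

Further compounds
F1 | step 4 | 2,5-dibromo-3,6-dimethoxy-1,4-benzoquinone | COC1=C(Br)C(=O)C(OC)=C(Br)C1=O
F2 | step 4 | 2,5-bis[4-(benzyloxy)phenyl]-3,6-dimethoxy-1,4-benzoquinone | COC1=C(c2ccc(OCc3ccccc3)cc2)C(=O)C(OC)=C(c2ccc(OCc3ccccc3)cc2)C1=O
F3 | step 5 | 2,5-bis[4-(benzyloxy)phenyl]-3,6-dioxocyclohexa-1,4-diene-1,4-diyl diacetate | CC(=O)OC1=C(c2ccc(OCc3ccccc3)cc2)C(=O)C(OC(C)=O)=C(c2ccc(OCc3ccccc3)cc2)C1=O
F4 | step 3 | rac-3-[4-(benzyloxy)phenyl]-2-hydroxypropanoic acid | OC(Cc1ccc(OCc2ccccc2)cc1)C(=O)O
F5 | step 3 | rac-S-phenyl 3-[4-(benzyloxy)phenyl]-2-hydroxypropanethioate | OC(Cc1ccc(OCc2ccccc2)cc1)C(=O)Sc1ccccc1
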